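A stirred flask of constant volume held substrate, partner and rival reagent, and the recipes differed in how substrate or rival went in.

| setting | eta | epsilon | winter | dawn | spring | summer |
|---|---|---|---|---|---|---|
| substrate | 0.24 M | 0.24 M | 0.24 M | 0.24 M (fed, over 15 min) | 0.24 M | 0.24 M (in portions, 2, over 15 min) |
| partner | 0.12 M | 0.18 M | 0.120 M | 0.120 M | 0.120 M | 0.120 M |
| rival reagent | 0.312 M | 0.312 M | 0.312 M | 0.312 M | 0.312 M (fed, over 15 min) | 0.312 M |
| remark | run made earlier | run made earlier | everything together at the start | all else is in the flask from the start; the feed brings no volume worth counting | all else is in the flask from the start; the feed brings no volume worth counting | first portion at the start, last at 15 min |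
| time |  |  | 80 min | 80 min | 80 min | 80 min |

| eta: time / min | eta: target / % | epsilon: time / min | epsilon: target / % |
|---|---|---|---|
| 8.00 | 15.7 | 0.667 | 5.0 |
| 20.0 | 15.9 | 1.33 | 10.8 |
| 40.0 | 14.4 | 2.50 | 14.9 |
| 60.0 | 13.7 | 4.00 | 18.4 |
| 80.0 | 13.1 | 8.00 | 22.5 |

(each reading ± 0.5 percentage points)

- the flask that comes out highest in amount of target, in percent of the substrate charged, or "all alike" when all lie within 1.5 percentage points (winter / dawn / spring / summer / all alike)
- target at the end, in percent of the substrate charged, winter
- target at the end, in percent of the substrate charged, dawn
- target at the end, in percent of the substrate charged, spring
- target at the end, in percent of the substrate charged, summer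

I took target to be a share of the substrate won against the rival, so I reckoned it as odds, target over the remainder, at 8.00 min in both earlier runs, and divided those odds by the charged ratio of partner to rival:

eta: 0.484

epsilon: 0.503

The two runs read alike within their scatter, so I carried their mean, 0.494, as the odds factor: the odds of substrate going to target for each unit of partner-to-rival ratio, an apparent selectivity factor. Winter repeats the eta charges, so I took its reading of 13.1% at 80.0 min.

For spring, I assumed a mean rival of half its charge, which is what a steady feed has delivered on average if none of it is consumed, so the ratio became twice as large, and eta kept 83.4% of its target to the end: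

odds 0.380, share 27.5%

The weak link was that this held partner at its charge, although I assumed each target spends one partner. Taking the mean partner as the charge less half of what target spends gave 0.101 M for eta and 0.0870 M for spring, less than eta:

odds 0.327, end target 20.5%

The forecast named spring, with 13.2% for winter, 5.5% for dawn, 24.5% for spring (range 19% to 30%) and 8.5% for summer. Its ground differed from mine: “This suggests the partner is the contested species”.

The flasks gave 13.3% in winter, 8.94% in dawn, 18.2% in spring and 9.48% in summer, so spring came out highest, 2.3 percentage points under my number.

    substrate + partner → target (k = 0.00990 /M/s)
    substrate + rival reagent → side product (k = 0.0110 /M/s)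
    partner → decomposed reagent (k = 0.00110 /s)
    target ⇌ isomer of the product (K = 0.550, k = 4.10 × 10⁻⁴ /s)

In spring, the target step had half its turnover behind it by 2.82 min and the side-product step by 11.4 min, and the mean rival over the first 15 min was 0.104 M, less than the 0.156 M I had assumed. At the end of the spring feed, 24.4% of the substrate stood beside 10.7% of the partner and 62.7% of the rival, each of its own charge, so the odds factor gave that substrate 0.77 points, and target with isomer of the product then rose 0.9 points. In dawn, the same reckoning at the end of the feed gave 2.5 points, and the rise was 2.8 points.

(All runs were computed on assumed constants; scatter was added.)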